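**Remark on the chemistry (assumption):** 3,5-dimethoxyphenol, 6-chlorohex-1-yne and racemic 1,2-epoxyheptane are taken as purchasable. Locants C1–C8a refer to the isochroman-1-one core (C1 carbonyl, O2, C3, C4, ring A = C4a–C8a) and C1'–C11' to the side chain.

## Analysis of the target

Compound 23 is a 3,4-dihydroisocoumarin: benzene ring A is fused to a δ-lactone (C1, O2, C3, C4), with phenols at C6 and C8 and an undecyl chain on C3 that carries a secondary alcohol at C6'. It has two stereocentres, C3 (R) and C6' (S). They are 1,7-related through five methylene groups, so neither can steer the other and each needs its own external source of chirality. C3 is flanked by two methylene groups (benzylic C4 and C1'), which makes it a poorly differentiated centre for any plan that sets it by reducing a ketone. The lactone opens with hydroxide or alkoxide, the free resorcinol is nucleophilic and easily oxidised, and the C6' carbinol can ionise or eliminate under strong Lewis acid. Ring A is 1,2,3,5-tetrasubstituted with three adjacent substituents (carbon at C4a, carboxyl at C8a, oxygen at C8), a pattern that electrophilic substitution of a resorcinol ether does not deliver cleanly. The strategy rests on this triad: C4a and C8a are neighbours carrying C4 and C1, and the C8 oxygen sits beside C8a. That is the arrangement produced when a 3-alkoxyaryne accepts a carbon nucleophile at the carbon remote from the alkoxy group and an electrophile at the adjacent one. If C3–C4 is raised to the alkyne oxidation level, C4, C3 and the whole side chain become one terminal alkyne, and C1 with both lactone oxygens is carbon dioxide.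

## Retrosynthetic reasoning

**23 to 22.** The last disconnection removes three O–C bonds: the methyl ethers on O6 and O8 and the benzyl ether on O6'. The oxygens stay capped until the end because free phenols or a free C6' hydroxyl would add to the aryne or be carboxylated in the key step. The forward step is a single Lewis-acid dealkylation that must leave C3–O2 and C6'–O intact.

**22 to 21.** The C3–H and C4–H bonds are removed, which leads back to isocoumarin 21. C3 becomes sp2 and can therefore originate from an alkyne carbon. The stereochemical problem becomes face selection on a flat enol lactone, for which a dedicated class of chiral hydrogenation catalysts exists. Opening the lactone to the ketone and reducing it was considered for this stage, but a ketone between two methylene groups offers little steric or electronic bias; that sequence is kept only as a fallback. The forward step must select one face under catalyst control alone and leave the benzyl ether and ring A untouched.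

**21 to 8, 17 and 18.** Three bonds are cut at once: C4–C4a, C8a–C1 and O2–C3. Any single C–C disconnection on a preformed benzoate would need an arene that already carries the three adjacent substituents. Cutting both ring A bonds together hands the regiochemical problem to aryne 19, where the C8 oxygen solves it. The gain is three skeletal bonds, the pyranone ring and full convergence: aryne precursor 8, alkyne 17 and CO2 18 together contain every carbon of the target. The forward reaction has to capture the aryne regioselectively with the copper acetylide, insert 18 into the aryl–copper bond faster than protonation, and close the carboxylate 20 onto the alkyne in the 6-endo mode.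

**8 to 6, 2 and 1.** Precursor 8 is cut at its O–S bond and at its C–Si bond. The C–Si bond lies between the phenol oxygen and a methoxy group, which is exactly the position addressed by directed ortho-metalation of carbamate 2. The carbamate in 6 is then exchanged for triflate without hydrolysis. This gives 8 from phenol 1 in three operations with the regiochemistry fixed by the directing groups.

**17 to 15, then to 11 and 13.** Alkyne 17 is cut at the O–benzyl bond and then at the C6–C7 bond of the tridecyne chain (C4'–C5' of the target), one carbon away from the carbinol. This gives Grignard reagent 14 (from chloride 11) and epoxide 13. The only chain stereocentre is thereby placed in a seven-carbon epoxide, and the C–C bond formation occurs at the unsubstituted epoxide carbon, so the configuration cannot be lost.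

**13 to 12, and 11 to 9.** Epoxide 13 comes from racemate 12 by hydrolytic kinetic resolution. Chloride 11 comes from 9 by C-silylation, which removes the acidic alkyne proton that would otherwise destroy the Grignard reagent.

## Alternatives that were turned down

**Alternative 1: cycloaddition construction of ring A.**
- Disconnection: ring A is cut at C5–C4a and C8–C8a, giving ynoate A1 (both carbinols already present as silyl ethers) and the bis-silyloxy diene A2.
- Forward key step: [4+2] addition of A2 across the triple bond of A1, then loss of the alkoxy group from the ketene-acetal carbon, aromatises the adduct to resorcylate A3.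
- For: the phenols are free from the start, so no late Lewis-acid dealkylation is needed. Polarity matching (nucleophilic diene terminus onto the ynoate β-carbon) gives the right orientation. C3 arrives as a finished carbinol, so no face-selective reduction is needed. On these points this plan is stronger than the chosen one.
- Against: a β-alkyl ynoate with a single activating group is a sluggish dienophile, and A2 is sensitive to heat and moisture, so the cycloaddition would need conditions under which the diene decays. A1 is a sixteen-carbon chain with two remote carbinols, each needing its own asymmetric step before ring A exists.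
- Comparison: the ring-forming step would sit late in a long linear sequence. The chosen route takes the ring A pattern from a cheap aromatic compound, has a longest linear sequence of six steps, and places its uncertain step on short fragments. It gives up the mild endgame in exchange.

**Alternative 2: enzymatic oxygen insertion with dynamic resolution.**
- Disconnection: O2 is removed from between C1 and C3, contracting the lactone to indanone A4 with the side chain on the carbon α to the ketone.
- Forward key step: a Baeyer–Villiger monooxygenase would insert oxygen on the alkyl side of the carbonyl in one enantiomer of A4 while the other racemises through its enol, giving lactone A5 with retention at the migrating carbon.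
- For: C3 and the lactone are set in one aerobic step, a racemate can in principle be converted completely, and the sequence could be shorter than the chosen one.
- Against: the electron-rich, doubly alkoxylated aryl carbon is intrinsically the better migrating group than a secondary alkyl carbon, so the enzyme must overturn the electronic preference. The methoxy group peri to the ketone and an eleven-carbon hydroxylated chain are far from the small substrates such enzymes usually accept. Racemisation at the α-carbon must keep pace near neutral pH. C6' still needs a separate asymmetric synthesis and the methyl ethers still have to be removed.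
- Comparison: in the chosen route the position of O2 is not a selectivity question, because it arrives bonded to C1 in 18. Both plans need a catalyst to be selected for C3, so they are equal there. The chosen route offers a known catalyst class plus a chemical fallback.

**Alternative 3: biomimetic aromatisation.**
- Disconnection: ring A is cut at C4a–C8a and the C4a carbonyl is restored, unfolding the resorcylate into the open-chain diketo-dioxinone A6.
- Forward key step: a mild amine base triggers attack of the dioxinone α-carbon on the distal ketone, and dehydration gives the acetonide-masked resorcylate A7. Desilylation and lactonisation with release of the acetonide would then reach the target without any ether cleavage.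
- For: it has the mildest conditions of all four plans, no aryl ether deprotection, unambiguous regiochemistry, and C3 set beforehand. Its endgame is stronger than that of the chosen route.
- Against: A6 must be made by C-acylation of a dioxinone enolate with an acyl donor that already carries both stereocentres. The C3 oxygen is β to the C4a carbonyl, which invites E1cB loss of the silyloxy group under the basic conditions that drive aromatisation. The polycarbonyl intermediates are hard to purify and store, and the linear sequence to the chiral chain is long.
- Comparison: the chosen route works through stable, storable fragments and is shorter. It pays with a final Lewis-acid step.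

Key step: step 8

## Route

Step 1
Reactants: 1 3,5-dimethoxyphenol
Product: 2 3,5-dimethoxyphenyl N-isopropylcarbamate
Conditions: i-PrNCO (1.5 equiv), Et3N (0.2 equiv), CH2Cl2, rt
Reagents that add atoms: isopropyl isocyanate, CC(C)N=C=O
Why: Amine-catalysed addition of a phenol to an isocyanate (carbamoylation); the N-monoalkyl carbamate is a strong ortho-directing group and can later be removed without hydrolysis.

Step 2
Reactants: 2 3,5-dimethoxyphenyl N-isopropylcarbamate
Product: 6 3,5-dimethoxy-2-(trimethylsilyl)phenyl N-isopropylcarbamate, via N-silyl carbamate 3 (not isolated), via aryllithium 4 (not isolated), via bis-silyl carbamate 5 (not isolated)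
Conditions: TBSOTf, TMEDA, Et2O, 0 °C → rt; n-BuLi, TMEDA, −78 °C; TMSCl, −78 °C → rt; aq. NaHSO4
Reagents that add atoms: chlorotrimethylsilane, C[Si](C)(C)Cl
Why: Directed ortho-metalation: after N-silylation masks the N–H, lithiation should occur at C2, the only position flanked by the carbamate (the stronger director) and a methoxy group; TMSCl traps the aryllithium at −78 °C before an anionic ortho-Fries shift can occur, and aqueous acid removes the N-silyl group.

Step 3
Reactants: 6 3,5-dimethoxy-2-(trimethylsilyl)phenyl N-isopropylcarbamate
Product: 8 3,5-dimethoxy-2-(trimethylsilyl)phenyl trifluoromethanesulfonate, via silylphenoxide 7 (not isolated)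
Conditions: Et2NH, DBU, MeCN, 40 °C; then PhNTf2, rt
Reagents that add atoms: N-phenylbis(trifluoromethanesulfonimide), O=S(=O)(N(c1ccccc1)S(=O)(=O)C(F)(F)F)C(F)(F)F
Why: DBU deprotonates the N–H and the carbamate fragments (E1cB) to phenoxide 7 and isopropyl isocyanate, which Et2NH scavenges as a urea; the mild triflating agent then sulfonylates the phenoxide without fluoride or acid, so the ortho C–Si bond should survive.

Step 4
Reactants: 9 6-chlorohex-1-yne
Product: 11 (6-chlorohex-1-yn-1-yl)trimethylsilane, via lithium acetylide 10 (not isolated)
Conditions: n-BuLi, THF, −78 °C; TMSCl, −78 °C → rt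
Reagents that add atoms: chlorotrimethylsilane, C[Si](C)(C)Cl
Why: Deprotonation of the terminal alkyne and C-silylation; the primary chloride is inert to the acetylide at low temperature, and the silyl cap removes the acidic proton that would quench the Grignard reagent of step 6.

Step 5
Reactants: 12 racemic 1,2-epoxyheptane
Product: 13 (S)-1,2-epoxyheptane
Conditions: (S,S)-(salen)Co(OAc) (0.5 mol%; salen = N,N'-bis(3,5-di-tert-butylsalicylidene)cyclohexane-1,2-diamine dianion), H2O (0.55 equiv), neat, 0 °C → rt; distillation
Reagents that add atoms: none
Why: Jacobsen hydrolytic kinetic resolution: the (S,S) cobalt salen catalyst should hydrolyse the R epoxide selectively and leave the S epoxide, which is distilled from the diol; this is the origin of the C6' stereocentre of the target.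

Step 6
Reactants: 11 (6-chlorohex-1-yn-1-yl)trimethylsilane; 13 (S)-1,2-epoxyheptane
Product: 15 (8S)-1-(trimethylsilyl)tridec-1-yn-8-ol, via Grignard reagent 14 (not isolated)
Conditions: Mg, I2 (cat.), THF, reflux; then CuI (10 mol%), 13, THF, −30 → 0 °C; aq. NH4Cl
Reagents that add atoms: none
Why: Grignard formation from the primary chloride followed by copper-catalysed SN2 opening of the terminal epoxide at its unsubstituted carbon; the stereocentre is not a reacting centre, and its descriptor stays S because the ranking O > chain CH2 > pentyl is the same before and after.

Step 7
Reactants: 15 (8S)-1-(trimethylsilyl)tridec-1-yn-8-ol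
Product: 17 (8S)-8-benzyloxytridec-1-yne, via silylalkyne benzyl ether 16 (not isolated)
Conditions: NaH, BnBr, Bu4NI (cat.), THF–DMF, 0 °C → rt; then MeOH, K2CO3, rt
Reagents that add atoms: benzyl bromide, BrCc1ccccc1
Why: Williamson etherification of the sodium alkoxide, followed in the same flask by methoxide-mediated protodesilylation of the alkynylsilane; the benzyl ether tolerates fluoride, carbonate and homogeneous hydrogenation and can be cleaved together with the methyl ethers at the end.

Step 8
Reactants: 8 3,5-dimethoxy-2-(trimethylsilyl)phenyl trifluoromethanesulfonate; 17 (8S)-8-benzyloxytridec-1-yne; 18 carbon dioxide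
Product: 21 3-[(6S)-6-benzyloxyundecyl]-6,8-dimethoxyisochromen-1-one, via 3,5-dimethoxybenzyne 19 (not isolated), via 2-alkynylbenzoate salt 20 (not isolated)
Conditions: (IPr)CuCl (10 mol%; IPr = 1,3-bis(2,6-diisopropylphenyl)imidazol-2-ylidene), CsF (3 equiv), Cs2CO3 (0.2 equiv), CO2 (1 atm), MeCN, 80 °C; 8 (1.5 equiv) added in portions
Reagents that add atoms: none
Why: Fluoride removes the trimethylsilyl group of 8 and triflate leaves, releasing aryne 19 slowly because CsF is sparingly soluble in MeCN. The catalyst is converted by fluoride and 17 into the monovalent copper acetylide, which adds across the strained triple bond: the alkynyl carbon bonds to the aryne carbon remote from the flanking methoxy group (future C4a) and copper ends on the carbon next to that methoxy group (future C8a), where the σ-withdrawing oxygen best stabilises the developing negative charge. CO2 inserts into the aryl–copper bond to give carboxylate 20 (C8a–C1), and the carboxylate oxygen attacks the copper-activated alkyne in a 6-endo-dig closure (O2–C3); protonation of the vinyl–copper bond at C4 by a further molecule of 17 regenerates the acetylide. The reaction type is the known NHC–copper-catalysed three-component coupling of arynes, terminal alkynes and CO2 to isocoumarins, applied here to a dimethoxyaryne and an alkyl alkyne. No stereocentre is formed, and the C6' benzyl ether is remote and inert. Aryne regiochemistry rests on the C8 methoxy group (distortion of the triple bond), the C6 methoxy group being meta to the attacked carbon. The preference for 6-endo over 5-exo closure rests on copper π-activation of an alkyl-substituted alkyne, whose distal carbon (C3) carries positive charge better. Carboxylation of the copper acetylide itself to a propiolate is reversible at this temperature and should not drain material.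

Step 9
Reactants: 21 3-[(6S)-6-benzyloxyundecyl]-6,8-dimethoxyisochromen-1-one
Product: 22 (3R)-3-[(6S)-6-benzyloxyundecyl]-6,8-dimethoxyisochroman-1-one
Conditions: H2 (50 bar), chiral ruthenium NHC–diamine catalyst (2 mol%; preformed from Ru(2-methylallyl)2(cod), SINpEt·HBF4, KOt-Bu and 1,2-diphenylethylenediamine; SINpEt = 1,3-bis[1-(1-naphthyl)ethyl]imidazolin-2-ylidene), NaOt-Bu (10 mol%), toluene, 25 °C
Reagents that add atoms: none
Why: Catalytic asymmetric hydrogenation of 3-substituted isocoumarins with chiral divalent ruthenium NHC–diamine catalysts is a known reaction class that includes 3-alkyl and 8-methoxy members; C3 is set by the catalyst alone (C6' is six atoms away), and the ligand antipode pair that gives the 3R series is fixed in a trial on a simple 3-alkylisocoumarin. The benzyl ether and ring A are not expected to be reduced under these homogeneous conditions.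

Step 10
Reactants: 22 (3R)-3-[(6S)-6-benzyloxyundecyl]-6,8-dimethoxyisochroman-1-one
Product: 23 (3R)-6,8-dihydroxy-3-[(6S)-6-hydroxyundecyl]isochroman-1-one
Conditions: BBr3 (6 equiv), CH2Cl2, −78 °C → rt; ice-water, aq. NaHCO3
Reagents that add atoms: none
Why: Lewis-acid ether cleavage: BBr3 coordinates each ether oxygen and bromide attacks the methyl or benzyl carbon, leaving aryl and secondary alkyl borates that hydrolyse on work-up; the C8 ether should cleave fastest through chelation to the lactone carbonyl. The C3–O2 and C6'–O bonds are not broken, so both stereocentres are retained.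

## Compound list

1 | 3,5-dimethoxyphenol | COc1cc(O)cc(OC)c1 | starting material
2 | 3,5-dimethoxyphenyl N-isopropylcarbamate | COc1cc(OC)cc(OC(=O)NC(C)C)c1 | intermediate
3 | 3,5-dimethoxyphenyl N-(tert-butyldimethylsilyl)-N-isopropylcarbamate | COc1cc(OC)cc(OC(=O)N(C(C)C)[Si](C)(C)C(C)(C)C)c1 | intermediate
4 | [2-(N-tert-butyldimethylsilyl-N-isopropylcarbamoyloxy)-4,6-dimethoxyphenyl]lithium | [Li]c1c(OC)cc(OC)cc1OC(=O)N(C(C)C)[Si](C)(C)C(C)(C)C | intermediate
5 | 3,5-dimethoxy-2-(trimethylsilyl)phenyl N-(tert-butyldimethylsilyl)-N-isopropylcarbamate | COc1cc(OC)c([Si](C)(C)C)c(OC(=O)N(C(C)C)[Si](C)(C)C(C)(C)C)c1 | intermediate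
6 | 3,5-dimethoxy-2-(trimethylsilyl)phenyl N-isopropylcarbamate | COc1cc(OC)c([Si](C)(C)C)c(OC(=O)NC(C)C)c1 | intermediate
7 | 3,5-dimethoxy-2-(trimethylsilyl)phenol, present as its phenoxide salt | COc1cc(OC)c([Si](C)(C)C)c(O)c1 | intermediate
8 | 3,5-dimethoxy-2-(trimethylsilyl)phenyl trifluoromethanesulfonate | COc1cc(OC)c([Si](C)(C)C)c(OS(=O)(=O)C(F)(F)F)c1 | intermediate
9 | 6-chlorohex-1-yne | C#CCCCCCl | starting material
10 | (6-chlorohex-1-yn-1-yl)lithium | [Li]C#CCCCCCl | intermediate
11 | (6-chlorohex-1-yn-1-yl)trimethylsilane | C[Si](C)(C)C#CCCCCCl | intermediate
12 | racemic 1,2-epoxyheptane (2-pentyloxirane) | CCCCCC1CO1 | starting material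
13 | (S)-1,2-epoxyheptane | CCCCC[C@H]1CO1 | intermediate
14 | [6-(trimethylsilyl)hex-5-yn-1-yl]magnesium chloride | C[Si](C)(C)C#CCCCC[Mg]Cl | intermediate
15 | (8S)-1-(trimethylsilyl)tridec-1-yn-8-ol | CCCCC[C@H](O)CCCCCC#C[Si](C)(C)C | intermediate
16 | [(8S)-8-benzyloxytridec-1-yn-1-yl]trimethylsilane | CCCCC[C@H](OCc1ccccc1)CCCCCC#C[Si](C)(C)C | intermediate
17 | (8S)-8-benzyloxytridec-1-yne | CCCCC[C@H](OCc1ccccc1)CCCCCC#C | intermediate
18 | carbon dioxide | O=C=O | starting material
19 | 3,5-dimethoxybenzyne | COC1=CC(OC)=CC#C1 | intermediate
20 | cesium 2-[(8S)-8-benzyloxytridec-1-yn-1-yl]-4,6-dimethoxybenzoate (in exchange with its copper carboxylate) | CCCCC[C@H](OCc1ccccc1)CCCCCC#Cc1cc(OC)cc(OC)c1C(=O)[O-].[Cs+] | intermediate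
21 | 3-[(6S)-6-benzyloxyundecyl]-6,8-dimethoxyisochromen-1-one | CCCCC[C@H](OCc1ccccc1)CCCCCC1=Cc2cc(OC)cc(OC)c2C(=O)O1 | intermediate
22 | (3R)-3-[(6S)-6-benzyloxyundecyl]-6,8-dimethoxyisochroman-1-one | CCCCC[C@H](OCc1ccccc1)CCCCC[C@@H]1Cc2cc(OC)cc(OC)c2C(=O)O1 | intermediate
23 | (3R)-6,8-dihydroxy-3-[(6S)-6-hydroxyundecyl]isochroman-1-one | CCCCC[C@H](O)CCCCC[C@@H]1Cc2cc(O)cc(O)c2C(=O)O1 | target

## Step count and risk

Total step count: 10. Longest linear sequence: 6 steps (for example steps 5, 6, 7, 8, 9, 10 from 12; the branches from 1 and from 9 are equally long).

**Step 8 (key step).** The most likely failure is protonation of the aryl–copper intermediate, or capture of a second aryne, before CO2 inserts. The electron-rich carboxylate may also be arylated on oxygen by further aryne. Closure in the 5-exo mode is the lesser concern. Fallback: setting out from 17, Sonogashira coupling (Pd(PPh3)2Cl2, CuI, Et3N, DMF, 70 °C) with methyl 4,6-dimethoxy-2-(trifluoromethylsulfonyloxy)benzoate F1 (made from purchased methyl 2-hydroxy-4,6-dimethoxybenzoate with Tf2O and pyridine) would give methyl 2-[(8S)-8-benzyloxytridec-1-yn-1-yl]-4,6-dimethoxybenzoate F2. Saponification (KOH, aqueous EtOH, reflux) would give 2-[(8S)-8-benzyloxytridec-1-yn-1-yl]-4,6-dimethoxybenzoic acid F3, and AgOTf-catalysed 6-endo-dig lactonisation would return to the route at 21. This gives up the three-component convergence but uses only established reactions.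

**Step 9.** Facial discrimination may be insufficient when C3 carries a long n-alkyl chain and the lactone carbonyl is crowded by the C8 methoxy group, or the turnover may be slow. Fallback: setting out from 21, KOH in aqueous EtOH opens the enol lactone to 2-[(8S)-8-benzyloxy-2-oxotridecyl]-4,6-dimethoxybenzoic acid F4. A ketoreductase chosen from a panel (NADPH with glucose and glucose dehydrogenase for recycling, phosphate buffer pH 7, 30 °C) reduces the ketone of the water-soluble carboxylate to 2-[(2R,8S)-8-benzyloxy-2-hydroxytridecyl]-4,6-dimethoxybenzoic acid F5. Acid (TsOH, toluene) closes the lactone and returns to the route at 22.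

**Step 2.** Metalation could occur in part between the two methoxy groups, or the carbamoyl group could migrate to carbon before silylation, if the temperature is not held. Fallback: setting out from 1, ortho-bromination (NBS, CH2Cl2, −78 °C → rt, with chromatographic removal of the para isomer) gives 2-bromo-3,5-dimethoxyphenol F6. O-Silylation (HMDS, THF, 70 °C) gives (2-bromo-3,5-dimethoxyphenoxy)trimethylsilane F7. Bromine–lithium exchange with n-BuLi (THF, −100 → −78 °C) triggers the retro-Brook shift of silicon from oxygen to carbon and gives phenoxide 7, which Tf2O converts to 8, where the route is rejoined.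

**Step 10.** Under excess Lewis acid the C6' oxygen may be lost by substitution or elimination, the non-chelated C6 methyl ether may cleave incompletely, or bromide may open the lactone at C3. Fallback: setting out from 22, hydrogenolysis (H2, 10% Pd/C, EtOAc) first removes the benzyl group and gives (3R)-3-[(6S)-6-hydroxyundecyl]-6,8-dimethoxyisochroman-1-one F8. The two methyl ethers are then cleaved with AlCl3 and EtSH (CH2Cl2, 0 °C → rt), in which the soft thiol attacks the methyl groups and the carbinol is held as an aluminium alkoxide. This returns to the route at 23.

## Further compounds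

F1 | step 8 | methyl 4,6-dimethoxy-2-(trifluoromethylsulfonyloxy)benzoate | COC(=O)c1c(OC)cc(OC)cc1OS(=O)(=O)C(F)(F)F
F2 | step 8 | methyl 2-[(8S)-8-benzyloxytridec-1-yn-1-yl]-4,6-dimethoxybenzoate | CCCCC[C@H](OCc1ccccc1)CCCCCC#Cc1cc(OC)cc(OC)c1C(=O)OC
F3 | step 8 | 2-[(8S)-8-benzyloxytridec-1-yn-1-yl]-4,6-dimethoxybenzoic acid | CCCCC[C@H](OCc1ccccc1)CCCCCC#Cc1cc(OC)cc(OC)c1C(=O)O
F4 | step 9 | 2-[(8S)-8-benzyloxy-2-oxotridecyl]-4,6-dimethoxybenzoic acid | CCCCC[C@H](OCc1ccccc1)CCCCCC(=O)Cc1cc(OC)cc(OC)c1C(=O)O
F5 | step 9 | 2-[(2R,8S)-8-benzyloxy-2-hydroxytridecyl]-4,6-dimethoxybenzoic acid | CCCCC[C@H](OCc1ccccc1)CCCCC[C@@H](O)Cc1cc(OC)cc(OC)c1C(=O)O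
F6 | step 2 | 2-bromo-3,5-dimethoxyphenol | COc1cc(O)c(Br)c(OC)c1
F7 | step 2 | (2-bromo-3,5-dimethoxyphenoxy)trimethylsilane | COc1cc(O[Si](C)(C)C)c(Br)c(OC)c1
F8 | step 10 | (3R)-3-[(6S)-6-hydroxyundecyl]-6,8-dimethoxyisochroman-1-one | CCCCC[C@H](O)CCCCC[C@@H]1Cc2cc(OC)cc(OC)c2C(=O)O1
A1 | alternative 1 | methyl (5R,11S)-5,11-bis(tert-butyldimethylsilyloxy)hexadec-2-ynoate | CCCCC[C@H](O[Si](C)(C)C(C)(C)C)CCCCC[C@@H](O[Si](C)(C)C(C)(C)C)CC#CC(=O)OC
A2 | alternative 1 | 1-methoxy-1,3-bis(trimethylsilyloxy)buta-1,3-diene | COC(O[Si](C)(C)C)=CC(=C)O[Si](C)(C)C
A3 | alternative 1 | methyl 2-[(2R,8S)-2,8-bis(tert-butyldimethylsilyloxy)tridecyl]-4,6-dihydroxybenzoate | CCCCC[C@H](O[Si](C)(C)C(C)(C)C)CCCCC[C@@H](O[Si](C)(C)C(C)(C)C)Cc1cc(O)cc(O)c1C(=O)OC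
A4 | alternative 2 | 2-[(6S)-6-hydroxyundecyl]-5,7-dimethoxyindan-1-one (racemic at C2) | CCCCC[C@H](O)CCCCCC1Cc2cc(OC)cc(OC)c2C1=O
A5 | alternative 2 | (3R)-3-[(6S)-6-hydroxyundecyl]-6,8-dimethoxyisochroman-1-one | CCCCC[C@H](O)CCCCC[C@@H]1Cc2cc(OC)cc(OC)c2C(=O)O1
A6 | alternative 3 | 6-[(6R,12S)-6,12-bis(tert-butyldimethylsilyloxy)-2,4-dioxoheptadecyl]-2,2-dimethyl-1,3-dioxin-4-one | CCCCC[C@H](O[Si](C)(C)C(C)(C)C)CCCCC[C@@H](O[Si](C)(C)C(C)(C)C)CC(=O)CC(=O)CC1=CC(=O)OC(C)(C)O1
A7 | alternative 3 | 5-[(2R,8S)-2,8-bis(tert-butyldimethylsilyloxy)tridecyl]-7-hydroxy-2,2-dimethyl-1,3-benzodioxin-4-one | CCCCC[C@H](O[Si](C)(C)C(C)(C)C)CCCCC[C@@H](O[Si](C)(C)C(C)(C)C)Cc1cc(O)cc2OC(C)(C)OC(=O)c12
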